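**Retrosynthetic overview**
- Ring A is the dihydrofuran fused to the styryl-bearing benzene; ring B is the dihydrofuran carrying the 2,4-dihydroxyphenyl group (benzofuran numbering O1, C2, C3, C3a, C7a in each). Target 27 comes from nonabenzyl ether 26 by one final debenzylation.
- Ring A (formed second): C2–C3 and O1–C2 from the o-quinone methide of a resveratrol-derived O-Boc salicylaldehyde (23 plus aryl Grignard 10) and the sulfonium ylide made from ring B alcohol 16.
- Ring B (formed first, key step): three-component annulation of O-Boc salicylaldehyde 4, aryl Grignard 10 and chiral sulfonium benzylide 11, forming C3–aryl, then C2–C3, then closing the ring through the O1–C2 bond.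
- Enabling feature: in ring B, O1 is a phenol oxygen ortho to C3a, so C3 can be exposed as the exocyclic carbon of an o-quinone methide of the central benzene ring. C2 is benzylic to the 2,4-dioxygenated ring, so it can be carried as a sulfonium ylide whose sulfide O1 then displaces. Both carbons are natively electrophilic; the ylide reverses the polarity of C2.
- Building blocks: 3-(benzyloxy)phenol, 2,4-bis(benzyloxy)benzaldehyde, 1-bromo-3,5-bis(benzyloxy)benzene (converted once into Grignard stock solution 10, which serves both annulations), resveratrol, isothiocineole.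

Key step: step 7

Assumption: the (1R,4R,5R)-sulfide 7 is taken to lead to the 2S,3S series in steps 7 and 14 (by analogy with its benzylidene-transfer epoxidations); if a model annulation shows the opposite sense, the (1S,4S,5S)-sulfide is used with no other change, and the sulfur centre of the sulfonium salts (benzyl on the less hindered lone pair) is not drawn.

Step 1
Reactants: 1 3-(benzyloxy)phenol
Product: 2 5-(benzyloxy)-2-bromophenol
Conditions: NBS (1.0 equiv), i-Pr2NH (10 mol%), CH2Cl2, −20 → 0 °C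
Reagents that add atoms: N-bromosuccinimide, O=C1CCC(=O)N1Br
Why: Amine-mediated ortho-bromination of a phenol (the N-bromoamine is delivered by hydrogen bonding to the OH) should go to the less hindered ortho position, which is also para to the benzyloxy group.

Step 2
Reactants: 2 5-(benzyloxy)-2-bromophenol
Product: 3 6-(benzyloxy)-3-bromo-2-hydroxybenzaldehyde
Conditions: MgCl2, Et3N, (CH2O)n, MeCN, reflux; then 1 M HCl
Reagents that add atoms: paraformaldehyde (as formaldehyde), C=O
Why: Casnati–Skattebøl ortho-formylation through the magnesium phenoxide can only take the one free ortho position, so the carbon that becomes C3 of ring B is placed between the two ring oxygens with the bromine next to the free OH.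

Step 3
Reactants: 3 6-(benzyloxy)-3-bromo-2-hydroxybenzaldehyde
Product: 4 tert-butyl 3-(benzyloxy)-6-bromo-2-formylphenyl carbonate
Conditions: Boc2O, i-Pr2NEt, DMAP (cat.), THF, 0 °C → rt
Reagents that add atoms: di-tert-butyl dicarbonate, CC(C)(C)OC(=O)OC(=O)OC(C)(C)C
Why: DMAP-catalysed O-acylation of the phenol gives the O-Boc salicylaldehyde needed for anionic release of an o-quinone methide.

Step 4
Reactants: 5 2,4-bis(benzyloxy)benzaldehyde
Product: 6 [2,4-bis(benzyloxy)phenyl]methanol
Conditions: NaBH4, MeOH/THF, 0 °C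
Reagents that add atoms: none
Why: Borohydride reduction of an aryl aldehyde to the benzylic alcohol.

Step 5
Reactants: 6 [2,4-bis(benzyloxy)phenyl]methanol; 7 (1R,4R,5R)-4,7,7-trimethyl-6-thiabicyclo[3.2.1]octane (isothiocineole)
Product: 8 (1R,4R,5R)-6-[2,4-bis(benzyloxy)benzyl]-4,7,7-trimethyl-6-thiabicyclo[3.2.1]octan-6-ium tetrafluoroborate
Conditions: HBF4·OEt2, CH2Cl2, 0 °C; Et2O (precipitation), used cold
Reagents that add atoms: tetrafluoroboric acid diethyl ether complex, [H+].F[B-](F)(F)F
Why: Acid-promoted SN1 S-alkylation of the sulfide by an electron-rich benzylic alcohol is the known salt formation for isothiocineole, with the benzyl group entering on the less hindered lone pair of sulfur.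

Step 6
Reactants: 9 1-bromo-3,5-bis(benzyloxy)benzene
Product: 10 [3,5-bis(benzyloxy)phenyl]magnesium bromide (THF stock solution)
Conditions: Mg turnings (I2, cat.), THF, 40 °C; titrated, kept under argon
Reagents that add atoms: magnesium, [Mg]
Why: Grignard reagent formation by insertion of magnesium into the aryl C–Br bond leaves the benzyl ethers untouched, and one titrated batch should supply both annulations (steps 7 and 14).

Step 7
Reactants: 4 tert-butyl 3-(benzyloxy)-6-bromo-2-formylphenyl carbonate; 10 [3,5-bis(benzyloxy)phenyl]magnesium bromide; 8 sulfonium tetrafluoroborate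
Product: 13 (2S,3S)-4-(benzyloxy)-2-[2,4-bis(benzyloxy)phenyl]-3-[3,5-bis(benzyloxy)phenyl]-7-bromo-2,3-dihydro-1-benzofuran, via sulfonium benzylide 11 (not isolated), via o-quinone methide 12 (not isolated)
Conditions: 4, 10 (1.05 equiv), THF, −78 °C; then 11 [from 8, LiN(SiMe3)2 (1.0 equiv), THF/CH2Cl2, −78 °C]; −78 → 0 °C
Reagents that add atoms: none
Why: Proposed new method: 10 adds to the aldehyde of 4, the magnesium alkoxide takes the Boc group from the neighbouring phenol oxygen and the phenoxide then expels tert-butyl carbonate to release o-quinone methide 12 near −40 °C; the preformed ylide 11 adds through its carbanion carbon (future C2) to the exocyclic carbon of 12 (future C3), and the phenoxide oxygen of the betaine (future O1) displaces the sulfide at C2, which forms the O1–C2 bond and closes ring B. C2 and C3 are both natively electrophilic quinone methide carbons, so their union rests on the polarity reversal the sulfonium ylide gives to C2; the closest known reaction types are the anionic o-quinone methide release from O-Boc salicylaldehydes with Grignard reagents, the formal [4+1] annulation of o-quinone methides with carbonyl-stabilised sulfonium or ammonium ylides to trans-2,3-dihydrobenzofurans, and benzylidene transfer from isothiocineole-derived benzylsulfonium salts in asymmetric epoxidation, the new element being a semi-stabilised chiral benzylide on an o-quinone methide. Ring B is closed in the 5-exo-tet mode by SN2 attack of O1 on C2. C2 is controlled by the sulfide, whose bicyclic frame leaves one face of the ylide carbon open, followed by inversion in the closure; C3 is controlled relative to C2 by the anti addition and the faster closure of the betaine that places the two aryl groups trans. The step needs addition to the quinone methide and not to the aldehyde (10 consumes the aldehyde at −78 °C before 11 is added), closure through the oxygen next to bromine (the other ring oxygen is a benzyl ether) and C- rather than O-alkylation (the ylide is fully preformed, so no electrophilic sulfonium salt remains).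

Step 8
Reactants: 13 (2S,3S)-7-bromo-dihydrobenzofuran
Product: 16 [(2S,3S)-4-(benzyloxy)-2-[2,4-bis(benzyloxy)phenyl]-3-[3,5-bis(benzyloxy)phenyl]-2,3-dihydro-1-benzofuran-7-yl]methanol, via aryllithium 14 (not isolated), via aldehyde 15 (not isolated)
Conditions: t-BuLi (2.1 equiv), THF, −78 °C; DMF, −78 → 0 °C; then NaBH4, MeOH, 0 °C
Reagents that add atoms: N,N-dimethylformamide, CN(C)C=O
Why: Bromine–lithium exchange (faster than any deprotonation at −78 °C), formylation with DMF and borohydride reduction in the same flask turn C7–Br into the C7–CH2OH handle without touching the ring B stereocentres.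

Step 9
Reactants: 16 ring B benzylic alcohol; 7 (1R,4R,5R)-isothiocineole
Product: 18 (1R,4R,5R)-6-{[(2S,3S)-4-(benzyloxy)-2-[2,4-bis(benzyloxy)phenyl]-3-[3,5-bis(benzyloxy)phenyl]-2,3-dihydro-1-benzofuran-7-yl]methyl}-4,7,7-trimethyl-6-thiabicyclo[3.2.1]octan-6-ium trifluoromethanesulfonate, via benzylic bromide 17 (not isolated)
Conditions: CBr4, PPh3, CH2Cl2, 0 °C; then 7, AgOSO2CF3, CH2Cl2, −20 °C → rt
Reagents that add atoms: silver trifluoromethanesulfonate, [Ag+].[O-]S(=O)(=O)C(F)(F)F
Why: Appel bromination under neutral conditions followed by silver-assisted S-alkylation of the sulfide gives the second benzylsulfonium salt without exposing the acid-labile C2–O1 bond of ring B to protic acid.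

Step 10
Reactants: 19 resveratrol
Product: 20 (E)-3,5,4'-tris(benzyloxy)stilbene
Conditions: BnBr, K2CO3, DMF, 60 °C
Reagents that add atoms: benzyl bromide, BrCc1ccccc1
Why: Williamson etherification of the three phenols.

Step 11
Reactants: 20 (E)-3,5,4'-tris(benzyloxy)stilbene
Product: 21 2,4-bis(benzyloxy)-6-[(E)-2-(4-(benzyloxy)phenyl)ethenyl]benzaldehyde
Conditions: POCl3, DMF, 0 → 60 °C; then H2O
Reagents that add atoms: N,N-dimethylformamide, CN(C)C=O; water, O
Why: Vilsmeier–Haack formylation at C2 of the 3,5-dibenzyloxy ring (para to one benzyloxy group, ortho to the other) is the known site for 3,5-dialkoxystilbenes.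

Step 12
Reactants: 21 stilbene aldehyde
Product: 22 4-(benzyloxy)-2-hydroxy-6-[(E)-2-(4-(benzyloxy)phenyl)ethenyl]benzaldehyde
Conditions: BCl3 (1.1 equiv), CH2Cl2, −78 °C
Reagents that add atoms: none
Why: Chelation-controlled Lewis-acid cleavage removes only the benzyl ether ortho to the aldehyde, because boron is held by the carbonyl oxygen.

Step 13
Reactants: 22 stilbene salicylaldehyde
Product: 23 tert-butyl 5-(benzyloxy)-2-formyl-3-[(E)-2-(4-(benzyloxy)phenyl)ethenyl]phenyl carbonate
Conditions: Boc2O, i-Pr2NEt, DMAP (cat.), THF, 0 °C → rt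
Reagents that add atoms: di-tert-butyl dicarbonate, CC(C)(C)OC(=O)OC(=O)OC(C)(C)C
Why: DMAP-catalysed O-acylation as in step 3.

Step 14
Reactants: 23 O-Boc stilbene salicylaldehyde; 10 [3,5-bis(benzyloxy)phenyl]magnesium bromide; 18 ring B sulfonium triflate
Product: 26 (2S,3S)-6-(benzyloxy)-2-[(2S,3S)-4-(benzyloxy)-2-[2,4-bis(benzyloxy)phenyl]-3-[3,5-bis(benzyloxy)phenyl]-2,3-dihydro-1-benzofuran-7-yl]-3-[3,5-bis(benzyloxy)phenyl]-4-[(E)-2-(4-(benzyloxy)phenyl)ethenyl]-2,3-dihydro-1-benzofuran, via sulfonium benzylide 24 (not isolated), via o-quinone methide 25 (not isolated)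
Conditions: 23, 10 (1.05 equiv), THF, −78 °C; then 24 [from 18, LiN(SiMe3)2 (1.0 equiv), THF/CH2Cl2, −78 °C]; −78 → 0 °C
Reagents that add atoms: none
Why: Proposed new method: the same three-component sequence as step 7 (Grignard addition, Boc transfer and loss of tert-butyl carbonate to o-quinone methide 25, 1,4-addition of ylide 24, 5-exo-tet SN2 closure by the phenoxide), closest known types being the O-Boc salicylaldehyde route to o-quinone methides and the [4+1] annulation of o-quinone methides with stabilised onium ylides; the sulfide sets C2 of ring A and the trans closure sets C3, the ring B centres being too remote to override the reagent, and the base-only release of 25 avoids the acid-induced cyclisation of a benzhydryl cation onto the neighbouring stilbene.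

Step 15
Reactants: 26 nonabenzyl ether
Product: 27 (2S,3S)-2-[(2S,3S)-3-(3,5-dihydroxyphenyl)-2-(2,4-dihydroxyphenyl)-4-hydroxy-2,3-dihydro-1-benzofuran-7-yl]-3-(3,5-dihydroxyphenyl)-4-[(E)-2-(4-hydroxyphenyl)ethenyl]-2,3-dihydro-1-benzofuran-6-ol (CNP0397447.1)
Conditions: BCl3 (excess), C6HMe5, CH2Cl2, −78 °C; then MeOH
Reagents that add atoms: none
Why: Lewis-acid debenzylation with pentamethylbenzene as a non-basic benzyl-cation scavenger cleaves aryl benzyl ethers at −78 °C without reducing the stilbene, and the low temperature should limit ionisation at C2 of both rings, whose trans arrangement is in any case the thermodynamic one.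

**Compound list**
1 | 3-(benzyloxy)phenol | Oc1cccc(OCc2ccccc2)c1 | starting material
2 | 5-(benzyloxy)-2-bromophenol | Oc1cc(OCc2ccccc2)ccc1Br | intermediate
3 | 6-(benzyloxy)-3-bromo-2-hydroxybenzaldehyde | O=Cc1c(O)c(Br)ccc1OCc1ccccc1 | intermediate
4 | tert-butyl 3-(benzyloxy)-6-bromo-2-formylphenyl carbonate | CC(C)(C)OC(=O)Oc1c(Br)ccc(OCc2ccccc2)c1C=O | intermediate
5 | 2,4-bis(benzyloxy)benzaldehyde | O=Cc1ccc(OCc2ccccc2)cc1OCc1ccccc1 | starting material
6 | [2,4-bis(benzyloxy)phenyl]methanol | OCc1ccc(OCc2ccccc2)cc1OCc1ccccc1 | intermediate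
7 | (1R,4R,5R)-4,7,7-trimethyl-6-thiabicyclo[3.2.1]octane (isothiocineole) | C[C@@H]1CC[C@@H]2C[C@H]1SC2(C)C | starting material
8 | (1R,4R,5R)-6-[2,4-bis(benzyloxy)benzyl]-4,7,7-trimethyl-6-thiabicyclo[3.2.1]octan-6-ium tetrafluoroborate | C[C@@H]1CC[C@@H]2C[C@H]1[S+](Cc1ccc(OCc3ccccc3)cc1OCc1ccccc1)C2(C)C.F[B-](F)(F)F | intermediate
9 | 1-bromo-3,5-bis(benzyloxy)benzene | Brc1cc(OCc2ccccc2)cc(OCc2ccccc2)c1 | starting material
10 | [3,5-bis(benzyloxy)phenyl]magnesium bromide | Br[Mg]c1cc(OCc2ccccc2)cc(OCc2ccccc2)c1 | intermediate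
11 | sulfonium benzylide of 8 (ylide carbon bearing the 2,4-bis(benzyloxy)phenyl group) | C[C@@H]1CC[C@@H]2C[C@H]1[S+]([CH-]c1ccc(OCc3ccccc3)cc1OCc1ccccc1)C2(C)C | intermediate
12 | 3-(benzyloxy)-6-bromo-2-[3,5-bis(benzyloxy)benzylidene]cyclohexa-3,5-dien-1-one (o-quinone methide) | O=C1C(Br)=CC=C(OCc2ccccc2)C1=Cc1cc(OCc2ccccc2)cc(OCc2ccccc2)c1 | intermediate
13 | (2S,3S)-4-(benzyloxy)-2-[2,4-bis(benzyloxy)phenyl]-3-[3,5-bis(benzyloxy)phenyl]-7-bromo-2,3-dihydro-1-benzofuran | Brc1ccc(OCc2ccccc2)c2c1O[C@H](c1ccc(OCc3ccccc3)cc1OCc1ccccc1)[C@H]2c1cc(OCc2ccccc2)cc(OCc2ccccc2)c1 | intermediate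
14 | 7-lithio analogue of 13 | [Li]c1ccc(OCc2ccccc2)c2c1O[C@H](c1ccc(OCc3ccccc3)cc1OCc1ccccc1)[C@H]2c1cc(OCc2ccccc2)cc(OCc2ccccc2)c1 | intermediate
15 | (2S,3S)-4-(benzyloxy)-2-[2,4-bis(benzyloxy)phenyl]-3-[3,5-bis(benzyloxy)phenyl]-2,3-dihydro-1-benzofuran-7-carbaldehyde | O=Cc1ccc(OCc2ccccc2)c2c1O[C@H](c1ccc(OCc3ccccc3)cc1OCc1ccccc1)[C@H]2c1cc(OCc2ccccc2)cc(OCc2ccccc2)c1 | intermediate
16 | [(2S,3S)-4-(benzyloxy)-2-[2,4-bis(benzyloxy)phenyl]-3-[3,5-bis(benzyloxy)phenyl]-2,3-dihydro-1-benzofuran-7-yl]methanol | OCc1ccc(OCc2ccccc2)c2c1O[C@H](c1ccc(OCc3ccccc3)cc1OCc1ccccc1)[C@H]2c1cc(OCc2ccccc2)cc(OCc2ccccc2)c1 | intermediate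
17 | 7-(bromomethyl) analogue of 16 | BrCc1ccc(OCc2ccccc2)c2c1O[C@H](c1ccc(OCc3ccccc3)cc1OCc1ccccc1)[C@H]2c1cc(OCc2ccccc2)cc(OCc2ccccc2)c1 | intermediate
18 | (1R,4R,5R)-6-{[(2S,3S)-4-(benzyloxy)-2-[2,4-bis(benzyloxy)phenyl]-3-[3,5-bis(benzyloxy)phenyl]-2,3-dihydro-1-benzofuran-7-yl]methyl}-4,7,7-trimethyl-6-thiabicyclo[3.2.1]octan-6-ium trifluoromethanesulfonate | C[C@@H]1CC[C@@H]2C[C@H]1[S+](Cc1ccc(OCc3ccccc3)c3c1O[C@H](c1ccc(OCc4ccccc4)cc1OCc1ccccc1)[C@H]3c1cc(OCc3ccccc3)cc(OCc3ccccc3)c1)C2(C)C.[O-]S(=O)(=O)C(F)(F)F | intermediate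
19 | resveratrol, (E)-3,5,4'-trihydroxystilbene | Oc1ccc(/C=C/c2cc(O)cc(O)c2)cc1 | starting material
20 | (E)-3,5,4'-tris(benzyloxy)stilbene | C(c1ccccc1)Oc1ccc(/C=C/c2cc(OCc3ccccc3)cc(OCc3ccccc3)c2)cc1 | intermediate
21 | 2,4-bis(benzyloxy)-6-[(E)-2-(4-(benzyloxy)phenyl)ethenyl]benzaldehyde | O=Cc1c(OCc2ccccc2)cc(OCc2ccccc2)cc1/C=C/c1ccc(OCc2ccccc2)cc1 | intermediate
22 | 4-(benzyloxy)-2-hydroxy-6-[(E)-2-(4-(benzyloxy)phenyl)ethenyl]benzaldehyde | O=Cc1c(O)cc(OCc2ccccc2)cc1/C=C/c1ccc(OCc2ccccc2)cc1 | intermediate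
23 | tert-butyl 5-(benzyloxy)-2-formyl-3-[(E)-2-(4-(benzyloxy)phenyl)ethenyl]phenyl carbonate | CC(C)(C)OC(=O)Oc1cc(OCc2ccccc2)cc(/C=C/c2ccc(OCc3ccccc3)cc2)c1C=O | intermediate
24 | sulfonium benzylide of 18 (ylide carbon on C7 of ring B) | C[C@@H]1CC[C@@H]2C[C@H]1[S+]([CH-]c1ccc(OCc3ccccc3)c3c1O[C@H](c1ccc(OCc4ccccc4)cc1OCc1ccccc1)[C@H]3c1cc(OCc3ccccc3)cc(OCc3ccccc3)c1)C2(C)C | intermediate
25 | 5-(benzyloxy)-3-[(E)-2-(4-(benzyloxy)phenyl)ethenyl]-2-[3,5-bis(benzyloxy)benzylidene]cyclohexa-3,5-dien-1-one (o-quinone methide) | O=C1C=C(OCc2ccccc2)C=C(/C=C/c2ccc(OCc3ccccc3)cc2)C1=Cc1cc(OCc2ccccc2)cc(OCc2ccccc2)c1 | intermediate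
26 | nonabenzyl ether of 27 (all nine phenols as benzyl ethers; 2S,3S in ring A and 2S,3S in ring B) | C(c5ccccc5)Oc1ccc(/C=C/c2cc(OCc5ccccc5)cc3c2[C@H](c2cc(OCc5ccccc5)cc(OCc5ccccc5)c2)[C@@H](c2ccc(OCc5ccccc5)c4c2O[C@H](c2ccc(OCc5ccccc5)cc2OCc5ccccc5)[C@H]4c2cc(OCc5ccccc5)cc(OCc5ccccc5)c2)O3)cc1 | intermediate
27 | (2S,3S)-2-[(2S,3S)-3-(3,5-dihydroxyphenyl)-2-(2,4-dihydroxyphenyl)-4-hydroxy-2,3-dihydro-1-benzofuran-7-yl]-3-(3,5-dihydroxyphenyl)-4-[(E)-2-(4-hydroxyphenyl)ethenyl]-2,3-dihydro-1-benzofuran-6-ol | Oc1ccc(/C=C/c2cc(O)cc3c2[C@H](c2cc(O)cc(O)c2)[C@@H](c2ccc(O)c4c2O[C@H](c2ccc(O)cc2O)[C@H]4c2cc(O)cc(O)c2)O3)cc1 | target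

**Step count and risks**
Total step count: 15. Longest linear sequence: 8 steps (1, 2, 3, 7, 8, 9, 14, 15).

Steps most likely to fail:

1. Step 7 (proposed new method). What may go wrong: the electron-rich sulfonium betaine may ionise at C2 before closure, or the two topicities of addition to the quinone methide may be poorly differentiated, so that stereochemical control is lost. The benzylide may also rearrange, or the quinone methide oligomerise, before the two meet. Fallback, setting out from 4 (with 10 and 5) and returning at 13: the quinone methide 12 is released from 4 and 10 as in step 7 and intercepted at −78 → 0 °C by the Breslow intermediate formed from aldehyde 5, 3-ethyl-5-(2-hydroxyethyl)-4-methylthiazolium bromide (20 mol%) and DBU. This nucleophilic acylation of an o-quinone methide should give 1-[2,4-bis(benzyloxy)phenyl]-2-[6-(benzyloxy)-3-bromo-2-hydroxyphenyl]-2-[3,5-bis(benzyloxy)phenyl]ethan-1-one F1. Asymmetric transfer hydrogenation with RuCl(TsDPEN)(p-cymene) (the enantiomer that delivers the drawn configuration, chosen on a model) in HCO2H/Et3N, with dynamic kinetic resolution of the enolisable diarylmethine centre, should give (2S)-1-[2,4-bis(benzyloxy)phenyl]-2-[6-(benzyloxy)-3-bromo-2-hydroxyphenyl]-2-[3,5-bis(benzyloxy)phenyl]ethan-1-ol F2. Camphorsulfonic acid (cat.) in CH2Cl2 at 0 °C then ionises the benzylic alcohol and O1 closes onto C2, the same bond as in step 7, to return to 13 as the trans isomer; only the diarylmethine centre of F2 matters, because C2 is reset in the closure.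

2. Step 14 (proposed new method). What may go wrong: the bulky ylide may add slowly to a quinone methide hindered on both sides, so that the quinone methide is consumed by reaction with its neighbouring styryl group or by dimerisation; reagent control may also be eroded by mismatched double stereodifferentiation. Fallback, setting out from 23 (with 10 and aldehyde 15, isolated by leaving out the NaBH4 treatment of step 8) and returning at 26: the quinone methide 25 is released from 23 and 10 as in step 14 and acylated by the Breslow intermediate of 15 (same thiazolium salt and DBU). This should give 1-[(2S,3S)-4-(benzyloxy)-2-[2,4-bis(benzyloxy)phenyl]-3-[3,5-bis(benzyloxy)phenyl]-2,3-dihydro-1-benzofuran-7-yl]-2-[4-(benzyloxy)-2-hydroxy-6-[(E)-2-(4-(benzyloxy)phenyl)ethenyl]phenyl]-2-[3,5-bis(benzyloxy)phenyl]ethan-1-one F3. Transfer hydrogenation with RuCl(TsDPEN)(p-cymene) of the appropriate handedness in HCO2H/Et3N under dynamic kinetic resolution should give the corresponding (2S)-ethan-1-ol F4, and pyridinium p-toluenesulfonate in CH2Cl2 closes ring A through O1–C2 to return to 26.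

3. Step 15. What may go wrong: during removal of nine benzyl groups the Lewis acid may open the dihydrofuran rings at C2, and the protonated stilbene may be attacked by the neighbouring resorcinol ring on C3 of ring A (Friedel–Crafts cyclisation). Fallback, setting out from 26 and returning at 27: nucleophilic debenzylation with NaSEt (excess) in DMF at 120 °C under argon, then acidification. This is an SN2 attack of thiolate at each benzylic carbon under basic conditions, so no cation forms at C2 and the stilbene is not protonated.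

**Further compounds**
F1 | step 7 | 1-[2,4-bis(benzyloxy)phenyl]-2-[6-(benzyloxy)-3-bromo-2-hydroxyphenyl]-2-[3,5-bis(benzyloxy)phenyl]ethan-1-one | O=C(c1ccc(OCc2ccccc2)cc1OCc1ccccc1)C(c1cc(OCc2ccccc2)cc(OCc2ccccc2)c1)c1c(O)c(Br)ccc1OCc1ccccc1
F2 | step 7 | (2S)-1-[2,4-bis(benzyloxy)phenyl]-2-[6-(benzyloxy)-3-bromo-2-hydroxyphenyl]-2-[3,5-bis(benzyloxy)phenyl]ethan-1-ol (carbinol centre as delivered by the catalyst, not decisive) | OC(c1ccc(OCc2ccccc2)cc1OCc1ccccc1)[C@@H](c1cc(OCc2ccccc2)cc(OCc2ccccc2)c1)c1c(O)c(Br)ccc1OCc1ccccc1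
F3 | step 14 | 1-[(2S,3S)-4-(benzyloxy)-2-[2,4-bis(benzyloxy)phenyl]-3-[3,5-bis(benzyloxy)phenyl]-2,3-dihydro-1-benzofuran-7-yl]-2-[4-(benzyloxy)-2-hydroxy-6-[(E)-2-(4-(benzyloxy)phenyl)ethenyl]phenyl]-2-[3,5-bis(benzyloxy)phenyl]ethan-1-one | O=C(c1ccc(OCc2ccccc2)c2c1O[C@H](c1ccc(OCc3ccccc3)cc1OCc1ccccc1)[C@H]2c1cc(OCc2ccccc2)cc(OCc2ccccc2)c1)C(c1cc(OCc2ccccc2)cc(OCc2ccccc2)c1)c1c(O)cc(OCc2ccccc2)cc1/C=C/c1ccc(OCc2ccccc2)cc1
F4 | step 14 | (2S)-ethan-1-ol corresponding to F3 (carbinol centre as delivered by the catalyst, not decisive) | OC(c1ccc(OCc2ccccc2)c2c1O[C@H](c1ccc(OCc3ccccc3)cc1OCc1ccccc1)[C@H]2c1cc(OCc2ccccc2)cc(OCc2ccccc2)c1)[C@@H](c1cc(OCc2ccccc2)cc(OCc2ccccc2)c1)c1c(O)cc(OCc2ccccc2)cc1/C=C/c1ccc(OCc2ccccc2)cc1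
F0 | step 15 | none | none
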